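**Plan**

- Cuts (target numbering C1 = OCH2, O2, C3 … C8a; primes = side chain): C6–C7 of the carbocycle (after C6=O ⇒ C6–OH), the C5–C6 two-carbon unit from the C4a carbonyl, C8–C8a (aldol), C3–C1' (vinyl anion + lactone), C3'–CH3 and C2'–C3'.
- Forward: L-isoleucine gives the stannylated side chain; its vinyllithium adds to 4-methoxy-5,6-dihydropyran-2-one and acid closes the pyran ring (O2, C1, C8a, C4a, C4, C3) first, as a 2,3-dihydro-4H-pyran-4-one.
- Then aldol at C8a with (S)-lactaldehyde, formyl-olefination at C4a, oxidation at C7, and closure of the carbocycle (C4a, C5, C6, C7, C8, C8a) last by SmI2 pinacol coupling of C6 with C7; oxidation at C6 and desilylation finish.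
- Enabling feature: the acyloin C6(=O)–C7(OH)CH3 lies between the pyran atoms C4a and C8a, so a vinylogous formyl group on C4a (O2–C3=C4–C4a=C5–C6H=O) and a methyl ketone on the C8a arm are 1,6-related, and the conjugated aldehyde is the carbonyl reduced first.
- Stereochemistry: C4', C5' from L-isoleucine; C3' by chelation-controlled MeMgBr addition; C8 and C8a by a Felkin-selective anti aldol with the lactate-derived aldehyde, whose own centre (C7) is then erased; C7 is re-made in the pinacol step, trans to the C8 silyloxy group.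

Key step: step 14

**Route**

Step 1
Reactants: 1 L-isoleucine
Product: 2 (2S,3S)-2-hydroxy-3-methylpentanoic acid
Conditions: NaNO2, 1 M aq. H2SO4, 0 °C → rt
Reagents that add atoms: water, O
Why: Diazotisation of the alpha-amino acid and hydrolysis through the alpha-lactone (double inversion, net retention) turns NH2 into OH, so C4' (S) and C5' (S) come from the chiral pool.

Step 2
Reactants: 2 (2S,3S)-2-hydroxy-3-methylpentanoic acid
Product: 3 (2S,3S)-2-hydroxy-N-methoxy-N,3-dimethylpentanamide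
Conditions: MeNHOMe·HCl, EDC·HCl, HOBt (cat.), N-methylmorpholine, CH2Cl2, 0 °C → rt
Reagents that add atoms: N,O-dimethylhydroxylamine hydrochloride, CNOC.Cl
Why: Carbodiimide-mediated amide coupling (Weinreb amide formation) gives an acyl donor that takes up only one organolithium, and the alpha-hydroxyl is left free because it is the chelating group of step 4.

Step 3
Reactants: 3 (2S,3S)-2-hydroxy-N-methoxy-N,3-dimethylpentanamide; 4 (E)-1,2-bis(tributylstannyl)ethene
Product: 6 (1E,4S,5S)-4-hydroxy-5-methyl-1-(tributylstannyl)hept-1-en-3-one, via stannylvinyllithium 5 (not isolated)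
Conditions: 4 (2.4 equiv), n-BuLi (2.3 equiv), THF, −78 °C; then 3, −78 → −30 °C; aq. NH4Cl
Reagents that add atoms: none
Why: Tin–lithium exchange on 4 gives the (E)-vinyllithium with retention, and its addition to the Weinreb amide stops at the chelated tetrahedral adduct (Weinreb ketone synthesis, first equivalent consumed by the hydroxyl), so the (E)-beta-stannyl enone appears only on work-up.

Step 4
Reactants: 6 (1E,4S,5S)-4-hydroxy-5-methyl-1-(tributylstannyl)hept-1-en-3-one
Product: 7 (1E,3R,4S,5S)-3,5-dimethyl-1-(tributylstannyl)hept-1-ene-3,4-diol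
Conditions: MeMgBr (3 equiv), THF, −78 °C; aq. NH4Cl
Reagents that add atoms: methylmagnesium bromide, C[Mg]Br
Why: The magnesium alkoxide of the alpha-hydroxy ketone locks C=O and C4'–O in a five-membered chelate and the Grignard reagent adds 1,2 from the face opposite the sec-butyl group (Cram chelate model), which sets C3' as R with O3' anti to O4'.

Step 5
Reactants: 7 (1E,3R,4S,5S)-3,5-dimethyl-1-(tributylstannyl)hept-1-ene-3,4-diol
Product: 8 (1E,3R,4S,5S)-4-[(tert-butyldimethylsilyl)oxy]-3,5-dimethyl-1-(tributylstannyl)hept-1-en-3-ol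
Conditions: TBSOTf (1.05 equiv), 2,6-lutidine, CH2Cl2, −78 °C
Reagents that add atoms: tert-butyldimethylsilyl trifluoromethanesulfonate, CC(C)(C)[Si](C)(C)OS(=O)(=O)C(F)(F)F
Why: Silyl triflate silylation at −78 °C discriminates the secondary from the tertiary allylic hydroxyl, which stays free (selective silyl ether formation).

Step 6
Reactants: 9 dihydro-2H-pyran-2,4(3H)-dione
Product: 10 4-methoxy-5,6-dihydro-2H-pyran-2-one
Conditions: Me2SO4, K2CO3, acetone, rt
Reagents that add atoms: dimethyl sulfate, COS(=O)(=O)OC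
Why: The enolised beta-keto lactone is O-methylated by the hard electrophile to the vinylogous carbonate (enol ether formation), which masks C4a as a latent ketone.

Step 7
Reactants: 8 (1E,3R,4S,5S)-4-[(tert-butyldimethylsilyl)oxy]-3,5-dimethyl-1-(tributylstannyl)hept-1-en-3-ol; 10 4-methoxy-5,6-dihydro-2H-pyran-2-one
Product: 13 6-[(1E,3R,4S,5S)-4-[(tert-butyldimethylsilyl)oxy]-3-hydroxy-3,5-dimethylhept-1-en-1-yl]-2,3-dihydro-4H-pyran-4-one, via dilithiated vinyl reagent 11 (not isolated), via lithium lactolate 12 (not isolated)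
Conditions: 8, n-BuLi (2.1 equiv), THF, −78 → −40 °C; then 10, −78 °C; then 0.5 M aq. HCl, THF, 0 °C → rt
Reagents that add atoms: water, O
Why: Tin–lithium exchange with retention gives the (E)-vinyllithium, which adds once to the lactone carbonyl (the future C3), and acid then hydrolyses the methyl enol ether and dehydrates the lactol, a Stork–Danheiser-type carbonyl transposition that delivers the pyran ring as the 6-alkenyl-2,3-dihydro-4H-pyran-4-one.

Step 8
Reactants: 14 ethyl (2S)-2-hydroxypropanoate (ethyl L-lactate)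
Product: 15 ethyl (2S)-2-[(triethylsilyl)oxy]propanoate
Conditions: TESCl, imidazole, CH2Cl2, 0 °C → rt
Reagents that add atoms: chlorotriethylsilane, CC[Si](CC)(CC)Cl
Why: Standard silyl ether formation; the triethylsilyl group is chosen because it can be removed later in the presence of the TBS ethers.

Step 9
Reactants: 15 ethyl (2S)-2-[(triethylsilyl)oxy]propanoate
Product: 16 (2S)-2-[(triethylsilyl)oxy]propanal
Conditions: DIBAL-H (iBu2AlH, 1.05 equiv), CH2Cl2, −78 °C; aq. potassium sodium tartrate (KNaC4H4O6)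
Reagents that add atoms: none
Why: DIBAL-H reduction of the ester at −78 °C stops at the aluminium hemiacetal, which gives the alpha-silyloxy aldehyde without loss of configuration (partial ester reduction).

Step 10
Reactants: 13 6-[(1E,3R,4S,5S)-4-[(tert-butyldimethylsilyl)oxy]-3-hydroxy-3,5-dimethylhept-1-en-1-yl]-2,3-dihydro-4H-pyran-4-one; 16 (2S)-2-[(triethylsilyl)oxy]propanal
Product: 18 (3S)-6-[(1E,3R,4S,5S)-4-[(tert-butyldimethylsilyl)oxy]-3-hydroxy-3,5-dimethylhept-1-en-1-yl]-3-[(1R,2S)-1-hydroxy-2-[(triethylsilyl)oxy]propyl]-2,3-dihydro-4H-pyran-4-one, via dilithium enolate 17 (not isolated)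
Conditions: LDA (LiN(iPr)2, 2.2 equiv), THF, −78 °C; then 16 (1.3 equiv), −78 °C, 15 min; AcOH, −78 °C
Reagents that add atoms: none
Why: Kinetic deprotonation at C8a gives the cyclic (E)-enolate, which reacts through a Zimmerman–Traxler chair (anti aldol, C8a relative to C8) on the Felkin–Anh face of the alpha-silyloxy aldehyde (new O8 anti to O7), so C8 (R) and C8a (S) are both relayed from the lactate centre.

Step 11
Reactants: 18 (3S)-6-[(1E,3R,4S,5S)-4-[(tert-butyldimethylsilyl)oxy]-3-hydroxy-3,5-dimethylhept-1-en-1-yl]-3-[(1R,2S)-1-hydroxy-2-[(triethylsilyl)oxy]propyl]-2,3-dihydro-4H-pyran-4-one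
Product: 19 (3S)-3-[(1R,2S)-1-[(tert-butyldimethylsilyl)oxy]-2-[(triethylsilyl)oxy]propyl]-6-[(1E,3R,4S,5S)-4-[(tert-butyldimethylsilyl)oxy]-3-hydroxy-3,5-dimethylhept-1-en-1-yl]-2,3-dihydro-4H-pyran-4-one
Conditions: TBSOTf (1.2 equiv), 2,6-lutidine, CH2Cl2, −78 °C
Reagents that add atoms: tert-butyldimethylsilyl trifluoromethanesulfonate, CC(C)(C)[Si](C)(C)OS(=O)(=O)C(F)(F)F
Why: Silylation with the silyl triflate under non-basic conditions protects the aldol hydroxyl without retro-aldol cleavage, the tertiary alcohol being too hindered to react at −78 °C (silyl ether formation).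

Step 12
Reactants: 19 (3S)-3-[(1R,2S)-1-[(tert-butyldimethylsilyl)oxy]-2-[(triethylsilyl)oxy]propyl]-6-[(1E,3R,4S,5S)-4-[(tert-butyldimethylsilyl)oxy]-3-hydroxy-3,5-dimethylhept-1-en-1-yl]-2,3-dihydro-4H-pyran-4-one; 20 (Z)-1-bromo-2-ethoxyethene
Product: 23 (2E)-2-[(3S)-3-[(1R,2S)-1-[(tert-butyldimethylsilyl)oxy]-2-hydroxypropyl]-6-[(1E,3R,4S,5S)-4-[(tert-butyldimethylsilyl)oxy]-3-hydroxy-3,5-dimethylhept-1-en-1-yl]-2,3-dihydro-4H-pyran-4-ylidene]acetaldehyde, via ethoxyvinyllithium 21 (not isolated), via carbinol dilithium salt 22 (not isolated)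
Conditions: 20 (3.2 equiv), n-BuLi (3 equiv), THF, −78 °C; then 19, LaCl3·2LiCl (1.1 equiv), −78 → −40 °C; then 0.5 M aq. HCl, THF, 0 °C → rt
Reagents that add atoms: water, O
Why: The alkoxyvinyl anion adds 1,2 to the lanthanum-activated vinylogous ester carbonyl C4a, and acid ionises the doubly allylic carbinol so that water enters at the ethoxy-bearing carbon and ethanol leaves (alkoxyvinyl addition and hydrolytic 1,3-transposition to the enal), which installs C5 and C6 as the push–pull dienal while the same acid cleaves the secondary TES ether.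

Step 13
Reactants: 23 (2E)-2-[(3S)-3-[(1R,2S)-1-[(tert-butyldimethylsilyl)oxy]-2-hydroxypropyl]-6-[(1E,3R,4S,5S)-4-[(tert-butyldimethylsilyl)oxy]-3-hydroxy-3,5-dimethylhept-1-en-1-yl]-2,3-dihydro-4H-pyran-4-ylidene]acetaldehyde
Product: 24 (2E)-2-[(3S)-3-[(1R)-1-[(tert-butyldimethylsilyl)oxy]-2-oxopropyl]-6-[(1E,3R,4S,5S)-4-[(tert-butyldimethylsilyl)oxy]-3-hydroxy-3,5-dimethylhept-1-en-1-yl]-2,3-dihydro-4H-pyran-4-ylidene]acetaldehyde
Conditions: IBX (1.5 equiv), DMSO, rt
Reagents that add atoms: none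
Why: IBX oxidises the only secondary alcohol to the methyl ketone and leaves the aldehyde, the tertiary alcohol and the silyl ethers alone (hypervalent iodine oxidation), which erases the lactate centre once it has done its work.

Step 14
Reactants: 24 (2E)-2-[(3S)-3-[(1R)-1-[(tert-butyldimethylsilyl)oxy]-2-oxopropyl]-6-[(1E,3R,4S,5S)-4-[(tert-butyldimethylsilyl)oxy]-3-hydroxy-3,5-dimethylhept-1-en-1-yl]-2,3-dihydro-4H-pyran-4-ylidene]acetaldehyde
Product: 25 (6R,7R,8R,8aS)-8-[(tert-butyldimethylsilyl)oxy]-3-[(1E,3R,4S,5S)-4-[(tert-butyldimethylsilyl)oxy]-3-hydroxy-3,5-dimethylhept-1-en-1-yl]-7-methyl-6,7,8,8a-tetrahydro-1H-isochromene-6,7-diol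
Conditions: SmI2 (3 equiv), t-BuOH (3 equiv), THF (high dilution), −78 → −40 °C; aq. potassium sodium tartrate (KNaC4H4O6)
Reagents that add atoms: none
Why: SmI2 transfers one electron to the conjugated aldehyde, the samarium-bound dienyl ketyl at C6 adds to the C7 ketone held on the same trivalent samarium, and a second electron transfer gives the samarium diolate; the closest known type is the SmI2-mediated intramolecular ketone–aldehyde pinacol coupling that gives cis-cyclohexane-1,2-diols trans to a neighbouring alkoxy group. The carbocycle (C4a, C5, C6, C7, C8, C8a) is closed at C6–C7 in the 6-exo-trig mode. C7 is controlled by the samarium bridge, which holds both new oxygens on one face, and that face should be the one anti to the axial C8 silyl ether (dipole and steric repulsion), leaving the C7 methyl cis to O8; C6 is set cis to O7 by the same bridge and is erased in step 15. The step needs reduction of the aldehyde before the alpha-silyloxy ketone (secured by its conjugation), bond formation at C6 and not at C4a or C3 of the delocalised radical (only C6 can reach C7 in a six-membered ring), and convergence of both C4a=C5 isomers (the ketyl has allyl-radical character, so this bond can rotate before closure).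

Step 15
Reactants: 25 (6R,7R,8R,8aS)-8-[(tert-butyldimethylsilyl)oxy]-3-[(1E,3R,4S,5S)-4-[(tert-butyldimethylsilyl)oxy]-3-hydroxy-3,5-dimethylhept-1-en-1-yl]-7-methyl-6,7,8,8a-tetrahydro-1H-isochromene-6,7-diol
Product: 26 (7S,8R,8aS)-8-[(tert-butyldimethylsilyl)oxy]-3-[(1E,3R,4S,5S)-4-[(tert-butyldimethylsilyl)oxy]-3-hydroxy-3,5-dimethylhept-1-en-1-yl]-7-hydroxy-7-methyl-1,7,8,8a-tetrahydro-6H-isochromen-6-one
Conditions: IBX (1.3 equiv), DMSO, rt
Reagents that add atoms: none
Why: IBX oxidises the secondary, doubly allylic C6 carbinol of the 1,2-diol to the ketone without glycol cleavage (hypervalent iodine oxidation), which removes the C6 centre and gives the conjugated acyloin.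

Step 16
Reactants: 26 (7S,8R,8aS)-8-[(tert-butyldimethylsilyl)oxy]-3-[(1E,3R,4S,5S)-4-[(tert-butyldimethylsilyl)oxy]-3-hydroxy-3,5-dimethylhept-1-en-1-yl]-7-hydroxy-7-methyl-1,7,8,8a-tetrahydro-6H-isochromen-6-one
Product: 27 (7S,8R,8aS)-3-[(1E,3R,4S,5S)-3,4-dihydroxy-3,5-dimethylhept-1-en-1-yl]-7,8-dihydroxy-7-methyl-1,7,8,8a-tetrahydro-6H-isochromen-6-one
Conditions: HF·pyridine, pyridine, THF, 0 °C → rt
Reagents that add atoms: none
Why: Fluoride cleaves both secondary TBS ethers under buffered conditions (fluoride desilylation) that spare the alpha-ketol and the beta-hydroxy ketone.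

**Compound list**

1 | L-isoleucine, (2S,3S)-2-amino-3-methylpentanoic acid | CC[C@H](C)[C@H](N)C(=O)O | starting material
2 | (2S,3S)-2-hydroxy-3-methylpentanoic acid | CC[C@H](C)[C@H](O)C(=O)O | intermediate
3 | (2S,3S)-2-hydroxy-N-methoxy-N,3-dimethylpentanamide | CC[C@H](C)[C@H](O)C(=O)N(C)OC | intermediate
4 | (E)-1,2-bis(tributylstannyl)ethene | CCCC[Sn](CCCC)(CCCC)/C=C/[Sn](CCCC)(CCCC)CCCC | starting material
5 | (E)-tributyl(2-lithioethenyl)stannane (not isolated) | [Li]/C=C/[Sn](CCCC)(CCCC)CCCC | intermediate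
6 | (1E,4S,5S)-4-hydroxy-5-methyl-1-(tributylstannyl)hept-1-en-3-one | CC[C@H](C)[C@H](O)C(=O)/C=C/[Sn](CCCC)(CCCC)CCCC | intermediate
7 | (1E,3R,4S,5S)-3,5-dimethyl-1-(tributylstannyl)hept-1-ene-3,4-diol | CC[C@H](C)[C@H](O)[C@](C)(O)/C=C/[Sn](CCCC)(CCCC)CCCC | intermediate
8 | (1E,3R,4S,5S)-4-[(tert-butyldimethylsilyl)oxy]-3,5-dimethyl-1-(tributylstannyl)hept-1-en-3-ol | CC[C@H](C)[C@H](O[Si](C)(C)C(C)(C)C)[C@](C)(O)/C=C/[Sn](CCCC)(CCCC)CCCC | intermediate
9 | dihydro-2H-pyran-2,4(3H)-dione | O=C1CCOC(=O)C1 | starting material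
10 | 4-methoxy-5,6-dihydro-2H-pyran-2-one | COC1=CC(=O)OCC1 | intermediate
11 | lithium (1E,3R,4S,5S)-4-[(tert-butyldimethylsilyl)oxy]-1-lithio-3,5-dimethylhept-1-en-3-olate (not isolated) | CC[C@H](C)[C@H](O[Si](C)(C)C(C)(C)C)[C@](C)(O[Li])/C=C/[Li] | intermediate
12 | dilithium dialkoxide of 2-[(1E,3R,4S,5S)-4-[(tert-butyldimethylsilyl)oxy]-3-hydroxy-3,5-dimethylhept-1-en-1-yl]-4-methoxy-5,6-dihydro-2H-pyran-2-ol, either configuration at the lactol carbon (not isolated) | CC[C@H](C)[C@H](O[Si](C)(C)C(C)(C)C)[C@](C)(O[Li])/C=C/C1(O[Li])C=C(OC)CCO1 | intermediate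
13 | 6-[(1E,3R,4S,5S)-4-[(tert-butyldimethylsilyl)oxy]-3-hydroxy-3,5-dimethylhept-1-en-1-yl]-2,3-dihydro-4H-pyran-4-one | CC[C@H](C)[C@H](O[Si](C)(C)C(C)(C)C)[C@](C)(O)/C=C/C1=CC(=O)CCO1 | intermediate
14 | ethyl (2S)-2-hydroxypropanoate (ethyl L-lactate) | C[C@H](O)C(=O)OCC | starting material
15 | ethyl (2S)-2-[(triethylsilyl)oxy]propanoate | C[C@H](O[Si](CC)(CC)CC)C(=O)OCC | intermediate
16 | (2S)-2-[(triethylsilyl)oxy]propanal | C[C@H](O[Si](CC)(CC)CC)C=O | intermediate
17 | dilithium salt of 13: C4 enolate of the pyranone (4-lithiooxy-2H-pyran) and side-chain lithium alkoxide (not isolated) | CC[C@H](C)[C@H](O[Si](C)(C)C(C)(C)C)[C@](C)(O[Li])/C=C/C1=CC(O[Li])=CCO1 | intermediate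
18 | (3S)-6-[(1E,3R,4S,5S)-4-[(tert-butyldimethylsilyl)oxy]-3-hydroxy-3,5-dimethylhept-1-en-1-yl]-3-[(1R,2S)-1-hydroxy-2-[(triethylsilyl)oxy]propyl]-2,3-dihydro-4H-pyran-4-one | CC[C@H](C)[C@H](O[Si](C)(C)C(C)(C)C)[C@](C)(O)/C=C/C1=CC(=O)[C@H]([C@@H](O)[C@H](C)O[Si](CC)(CC)CC)CO1 | intermediate
19 | (3S)-3-[(1R,2S)-1-[(tert-butyldimethylsilyl)oxy]-2-[(triethylsilyl)oxy]propyl]-6-[(1E,3R,4S,5S)-4-[(tert-butyldimethylsilyl)oxy]-3-hydroxy-3,5-dimethylhept-1-en-1-yl]-2,3-dihydro-4H-pyran-4-one | CC[C@H](C)[C@H](O[Si](C)(C)C(C)(C)C)[C@](C)(O)/C=C/C1=CC(=O)[C@H]([C@@H](O[Si](C)(C)C(C)(C)C)[C@H](C)O[Si](CC)(CC)CC)CO1 | intermediate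
20 | (Z)-1-bromo-2-ethoxyethene | CCO/C=C\Br | starting material
21 | (Z)-2-ethoxyvinyllithium (not isolated) | CCO/C=C\[Li] | intermediate
22 | dilithium dialkoxide of (3S)-3-[(1R,2S)-1-[(tert-butyldimethylsilyl)oxy]-2-[(triethylsilyl)oxy]propyl]-4-[(Z)-2-ethoxyethenyl]-6-[(1E,3R,4S,5S)-4-[(tert-butyldimethylsilyl)oxy]-3-hydroxy-3,5-dimethylhept-1-en-1-yl]-3,4-dihydro-2H-pyran-4-ol, either configuration at C4 of the pyran (not isolated) | CC[C@H](C)[C@H](O[Si](C)(C)C(C)(C)C)[C@](C)(O[Li])/C=C/C1=CC(O[Li])(/C=C\OCC)[C@H]([C@@H](O[Si](C)(C)C(C)(C)C)[C@H](C)O[Si](CC)(CC)CC)CO1 | intermediate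
23 | (2E)-2-[(3S)-3-[(1R,2S)-1-[(tert-butyldimethylsilyl)oxy]-2-hydroxypropyl]-6-[(1E,3R,4S,5S)-4-[(tert-butyldimethylsilyl)oxy]-3-hydroxy-3,5-dimethylhept-1-en-1-yl]-2,3-dihydro-4H-pyran-4-ylidene]acetaldehyde; formyl group on the side of pyran C3, the isomer that cyclises, the push–pull double bond being labile | CC[C@H](C)[C@H](O[Si](C)(C)C(C)(C)C)[C@](C)(O)/C=C/C1=C/C(=C/C=O)[C@H]([C@@H](O[Si](C)(C)C(C)(C)C)[C@H](C)O)CO1 | intermediate
24 | (2E)-2-[(3S)-3-[(1R)-1-[(tert-butyldimethylsilyl)oxy]-2-oxopropyl]-6-[(1E,3R,4S,5S)-4-[(tert-butyldimethylsilyl)oxy]-3-hydroxy-3,5-dimethylhept-1-en-1-yl]-2,3-dihydro-4H-pyran-4-ylidene]acetaldehyde | CC[C@H](C)[C@H](O[Si](C)(C)C(C)(C)C)[C@](C)(O)/C=C/C1=C/C(=C/C=O)[C@H]([C@@H](O[Si](C)(C)C(C)(C)C)C(C)=O)CO1 | intermediate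
25 | (6R,7R,8R,8aS)-8-[(tert-butyldimethylsilyl)oxy]-3-[(1E,3R,4S,5S)-4-[(tert-butyldimethylsilyl)oxy]-3-hydroxy-3,5-dimethylhept-1-en-1-yl]-7-methyl-6,7,8,8a-tetrahydro-1H-isochromene-6,7-diol | CC[C@H](C)[C@H](O[Si](C)(C)C(C)(C)C)[C@](C)(O)/C=C/C1=CC2=C[C@@H](O)[C@@](C)(O)[C@H](O[Si](C)(C)C(C)(C)C)[C@@H]2CO1 | intermediate
26 | (7S,8R,8aS)-8-[(tert-butyldimethylsilyl)oxy]-3-[(1E,3R,4S,5S)-4-[(tert-butyldimethylsilyl)oxy]-3-hydroxy-3,5-dimethylhept-1-en-1-yl]-7-hydroxy-7-methyl-1,7,8,8a-tetrahydro-6H-isochromen-6-one | CC[C@H](C)[C@H](O[Si](C)(C)C(C)(C)C)[C@](C)(O)/C=C/C1=CC2=CC(=O)[C@@](C)(O)[C@H](O[Si](C)(C)C(C)(C)C)[C@@H]2CO1 | intermediate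
27 | (7S,8R,8aS)-3-[(1E,3R,4S,5S)-3,4-dihydroxy-3,5-dimethylhept-1-en-1-yl]-7,8-dihydroxy-7-methyl-1,7,8,8a-tetrahydro-6H-isochromen-6-one (CNP0291643.10) | CC[C@H](C)[C@H](O)[C@](C)(O)/C=C/C1=CC2=CC(=O)[C@@](C)(O)[C@H](O)[C@@H]2CO1 | target

**Step count and risks**

Total step count: 16. Longest linear sequence: 13 steps (1, 2, 3, 4, 5, 7, 10, 11, 12, 13, 14, 15, 16).

Steps most likely to fail:

Step 14. The delocalised ketyl may be reduced further or dimerise instead of closing, the allylic or alpha silyloxy groups may be lost reductively, or facial control at C7 may be incomplete. The fallback closes the same bond by carbene catalysis instead of electron transfer. It sets out from 24, which would be treated with 2-(pentafluorophenyl)-6,7-dihydro-5H-pyrrolo[2,1-c][1,2,4]triazol-2-ium tetrafluoroborate (20 mol %) and Et3N in THF at 40 °C. The Breslow intermediate formed at C6 should add to the C7 ketone (intramolecular crossed benzoin) and give the acyloin at the right oxidation level, so the route is rejoined at 26 and step 15 is not needed. Facial selectivity at C7 is less certain here than in the pinacol route, because the bulky carbene unit on C6 would then sit near the axial C8 silyl ether.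

Step 12. The hindered carbonyl may be enolised at C8a with beta-elimination of the C8 silyloxy group instead of undergoing addition. In the acid stage, water may capture the cation at C3 (the normal Stork–Danheiser course), opening the pyran and re-closing through the new aldehyde, or C8a may epimerise through the dienol. The fallback avoids a free cation. It sets out from 19, which with ethynylmagnesium bromide (HC≡CMgBr) and LaCl3·2LiCl would give the propargylic carbinol F1. A Meyer–Schuster rearrangement with Ph3PAuNTf2 (monovalent gold, 2 mol %) in toluene/MeOH would then shift the oxygen to the alkyne terminus and give the TES-protected dienal F2. PPTS in MeOH would remove the triethylsilyl group and return the route at 23.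

Step 16. Cleavage of the hindered C8 silyl ether may be slow, and prolonged exposure may open the beta-hydroxy ketone by retro-aldol reaction or dehydrate it. The fallback changes the order of events. It sets out from 25, which has no ketone; HF·pyridine would remove both TBS groups there to give the pentaol F3. MnO2 in CH2Cl2 would then oxidise only the allylic C6 carbinol, the other secondary alcohols not being allylic, and the route is rejoined at 27.

**Further compounds**

F0 | step 14 | none | none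
F1 | step 12 | (3S)-3-[(1R,2S)-1-[(tert-butyldimethylsilyl)oxy]-2-[(triethylsilyl)oxy]propyl]-6-[(1E,3R,4S,5S)-4-[(tert-butyldimethylsilyl)oxy]-3-hydroxy-3,5-dimethylhept-1-en-1-yl]-4-ethynyl-3,4-dihydro-2H-pyran-4-ol, either configuration at C4 | CC[C@H](C)[C@H](O[Si](C)(C)C(C)(C)C)[C@](C)(O)/C=C/C1=CC(O)(C#C)[C@H]([C@@H](O[Si](C)(C)C(C)(C)C)[C@H](C)O[Si](CC)(CC)CC)CO1
F2 | step 12 | (2E)-2-[(3S)-3-[(1R,2S)-1-[(tert-butyldimethylsilyl)oxy]-2-[(triethylsilyl)oxy]propyl]-6-[(1E,3R,4S,5S)-4-[(tert-butyldimethylsilyl)oxy]-3-hydroxy-3,5-dimethylhept-1-en-1-yl]-2,3-dihydro-4H-pyran-4-ylidene]acetaldehyde | CC[C@H](C)[C@H](O[Si](C)(C)C(C)(C)C)[C@](C)(O)/C=C/C1=C/C(=C/C=O)[C@H]([C@@H](O[Si](C)(C)C(C)(C)C)[C@H](C)O[Si](CC)(CC)CC)CO1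
F3 | step 16 | (6R,7R,8R,8aS)-3-[(1E,3R,4S,5S)-3,4-dihydroxy-3,5-dimethylhept-1-en-1-yl]-7-methyl-6,7,8,8a-tetrahydro-1H-isochromene-6,7,8-triol | CC[C@H](C)[C@H](O)[C@](C)(O)/C=C/C1=CC2=C[C@@H](O)[C@@](C)(O)[C@H](O)[C@@H]2CO1
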